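**Retrosynthetic overview**
1. Target 30 ⇐ bis-MOM flavan 29 ⇐ ring C closed last by Mitsunobu O1–C2 bond formation (inversion) from (1S)-1,3-diarylpropan-1-ol 28 ⇐ ketoreductase reduction of ketone 27.
2. 27 ⇐ conjugate reduction and deallylation of the chalcone from Claisen–Schmidt union of ring-B methyl ketone 24 with ring-A aldehyde 8.
3. 24 ⇐ aryl bromide → allyl (Stille) → prenyl (cross-metathesis); the 3S carbinol comes from Jacobsen epoxidation and hydride opening of chromene 17.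
4. 17 ⇐ propargyl aryl ether rearrangement on 2-bromo-4,5-dihydroxyacetophenone (from 4-bromoveratrole); 8 ⇐ aromatic Claisen rearrangement of the prenyl ether of 2,4-dihydroxybenzaldehyde.
5. Ring order: benzene rings A and B are bought; the dimethylpyran ring is formed first (step 11); the flavan pyran ring C is formed last (step 21).

Assumption: the SMILES is read as 2R at the flavan carbon and 3S at the carbinol carbon of the dimethylpyran ring (CIP analysis of the string as given).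

**Fragment A (ring-A aldehyde)**

Step 1
Reactants: 1 2,4-dihydroxybenzaldehyde; 2 1-bromo-3-methylbut-2-ene (prenyl bromide)
Product: 3 2-hydroxy-4-[(3-methylbut-2-en-1-yl)oxy]benzaldehyde
Conditions: K2CO3 (1.05 equiv), acetone, 56 °C
Reagents that add atoms: none
Why: Williamson ether synthesis; the 2-OH is hydrogen-bonded to the aldehyde, so one equivalent of weak base alkylates only the 4-OH.

Step 2
Reactants: 3 2-hydroxy-4-[(3-methylbut-2-en-1-yl)oxy]benzaldehyde
Product: 4 2-formyl-5-[(3-methylbut-2-en-1-yl)oxy]phenyl 2,2-dimethylpropanoate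
Conditions: PivCl, Et3N, DMAP (cat.), CH2Cl2, 0 °C to rt
Reagents that add atoms: pivaloyl chloride, CC(C)(C)C(=O)Cl
Why: DMAP-catalysed O-acylation removes the chelated phenol (no bond fixation towards C3) and places a bulky, heat-stable group next to C3.

Step 3
Reactants: 4 2-formyl-5-[(3-methylbut-2-en-1-yl)oxy]phenyl 2,2-dimethylpropanoate
Product: 5 2-formyl-5-hydroxy-4-(2-methylbut-3-en-2-yl)phenyl 2,2-dimethylpropanoate
Conditions: PhNEt2, 195 °C, sealed tube, Ar
Reagents that add atoms: none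
Why: Aromatic Claisen rearrangement ([3,3]-sigmatropic); with C3 flanked by the pivalate the prenyl terminus goes to C5 and rearomatisation gives the 1,1-dimethylallyl phenol, the basic solvent suppressing acid-catalysed cyclisation.

Step 4
Reactants: 5 2-formyl-5-hydroxy-4-(2-methylbut-3-en-2-yl)phenyl 2,2-dimethylpropanoate
Product: 6 2-formyl-5-(methoxymethoxy)-4-(2-methylbut-3-en-2-yl)phenyl 2,2-dimethylpropanoate
Conditions: MOMCl, i-Pr2NEt, CH2Cl2, 0 °C to rt
Reagents that add atoms: chloromethyl methyl ether, COCCl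
Why: Acetal-type O-alkylation (MOM protection) of the acidic phenol para to the aldehyde; the ester is inert.

Step 5
Reactants: 6 2-formyl-5-(methoxymethoxy)-4-(2-methylbut-3-en-2-yl)phenyl 2,2-dimethylpropanoate
Product: 7 2-hydroxy-4-(methoxymethoxy)-5-(2-methylbut-3-en-2-yl)benzaldehyde
Conditions: K2CO3, MeOH, rt
Reagents that add atoms: none
Why: Base-catalysed transesterification (methanolysis) of the aryl pivalate, activated by the ortho aldehyde; the MOM ether is base-stable.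

Step 6
Reactants: 7 2-hydroxy-4-(methoxymethoxy)-5-(2-methylbut-3-en-2-yl)benzaldehyde
Product: 8 4-(methoxymethoxy)-5-(2-methylbut-3-en-2-yl)-2-(prop-2-en-1-yloxy)benzaldehyde
Conditions: allyl bromide, K2CO3, DMF, rt
Reagents that add atoms: allyl bromide, C=CCBr
Why: Williamson ether synthesis; the allyl ether survives base and hydride and is later removed under neutral conditions in the presence of MOM groups.

**Fragment B (ring-B methyl ketone)**

Step 7
Reactants: 9 4-bromo-1,2-dimethoxybenzene; 10 acetyl chloride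
Product: 11 1-(2-bromo-4,5-dimethoxyphenyl)ethan-1-one
Conditions: AlCl3 (1.2 equiv), CH2Cl2, 0 °C
Reagents that add atoms: none
Why: Friedel–Crafts acylation para to the 2-methoxy group (ortho to Br), the established site for 4-bromoveratrole; no stereocentre is created.

Step 8
Reactants: 11 1-(2-bromo-4,5-dimethoxyphenyl)ethan-1-one
Product: 12 1-(2-bromo-4,5-dihydroxyphenyl)ethan-1-one
Conditions: BBr3 (3 equiv), CH2Cl2, −78 °C to rt; then H2O
Reagents that add atoms: none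
Why: Lewis-acid ether cleavage (BBr3 demethylation) of both aryl methyl ethers; ketone and aryl bromide are untouched.

Step 9
Reactants: 12 1-(2-bromo-4,5-dihydroxyphenyl)ethan-1-one; 13 3-chloro-3-methylbut-1-yne
Product: 14 1-{2-bromo-5-hydroxy-4-[(2-methylbut-3-yn-2-yl)oxy]phenyl}ethan-1-one
Conditions: K2CO3 (1.05 equiv), CuI (5 mol %), acetone, 56 °C, Ar
Reagents that add atoms: none
Why: Copper-catalysed propargylic O-alkylation; one equivalent of weak base ionises only the more acidic phenol para to the acetyl group, so the ether forms there.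

Step 10
Reactants: 14 1-{2-bromo-5-hydroxy-4-[(2-methylbut-3-yn-2-yl)oxy]phenyl}ethan-1-one
Product: 15 1-{2-bromo-5-(methoxymethoxy)-4-[(2-methylbut-3-yn-2-yl)oxy]phenyl}ethan-1-one
Conditions: MOMCl, i-Pr2NEt, CH2Cl2, 0 °C to rt
Reagents that add atoms: chloromethyl methyl ether, COCCl
Why: MOM protection (O-alkylation) of the remaining phenol before the thermal step and the oxidation.

Step 11
Reactants: 15 1-{2-bromo-5-(methoxymethoxy)-4-[(2-methylbut-3-yn-2-yl)oxy]phenyl}ethan-1-one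
Product: 17 1-[5-bromo-8-(methoxymethoxy)-2,2-dimethyl-2H-chromen-6-yl]ethan-1-one, via ortho-allenylphenol 16 (not isolated)
Conditions: PhNEt2, 190 °C, Ar
Reagents that add atoms: none
Why: Propargyl Claisen rearrangement to the only free ortho carbon, then 1,5-hydrogen shift and oxa-6π electrocyclisation, closes the dimethylpyran ring.

Step 12
Reactants: 17 1-[5-bromo-8-(methoxymethoxy)-2,2-dimethyl-2H-chromen-6-yl]ethan-1-one
Product: 18 1-[(3S,4S)-5-bromo-3,4-epoxy-8-(methoxymethoxy)-2,2-dimethyl-3,4-dihydro-2H-chromen-6-yl]ethan-1-one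
Conditions: (S,S)-(salen)MnCl (4 mol %; salen = N,N′-bis(3,5-di-tert-butylsalicylidene)cyclohexane-1,2-diamine dianion), 4-phenylpyridine N-oxide, aq. NaOCl (pH 11.3), CH2Cl2, 0 °C
Reagents that add atoms: sodium hypochlorite, [Na+].[O-]Cl
Why: Jacobsen–Katsuki asymmetric epoxidation; the (S,S)-salen manganese oxo species delivers oxygen to one face of the cis, aryl-conjugated chromene alkene and sets 3S,4S, the first stereocentres, under catalyst control.

Step 13
Reactants: 18 1-[(3S,4S)-5-bromo-3,4-epoxy-8-(methoxymethoxy)-2,2-dimethyl-3,4-dihydro-2H-chromen-6-yl]ethan-1-one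
Product: 19 (1RS)-1-[(3S)-5-bromo-3-hydroxy-8-(methoxymethoxy)-2,2-dimethyl-3,4-dihydro-2H-chromen-6-yl]ethan-1-ol
Conditions: LiAlH4, THF, 0 °C to rt
Reagents that add atoms: none
Why: Hydride SN2 epoxide opening at benzylic C4 (C3 is neopentyl) leaves the C3–O bond and its S configuration intact; the ketone is reduced at the same time to an inconsequential epimer mixture.

Step 14
Reactants: 19 (1RS)-1-[(3S)-5-bromo-3-hydroxy-8-(methoxymethoxy)-2,2-dimethyl-3,4-dihydro-2H-chromen-6-yl]ethan-1-ol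
Product: 20 1-[(3S)-5-bromo-3-hydroxy-8-(methoxymethoxy)-2,2-dimethyl-3,4-dihydro-2H-chromen-6-yl]ethan-1-one
Conditions: MnO2 (activated, excess), CH2Cl2, rt
Reagents that add atoms: none
Why: Chemoselective MnO2 oxidation of the benzylic carbinol back to the aryl ketone; the non-benzylic ring carbinol is inert.

Step 15
Reactants: 20 1-[(3S)-5-bromo-3-hydroxy-8-(methoxymethoxy)-2,2-dimethyl-3,4-dihydro-2H-chromen-6-yl]ethan-1-one; 21 tributyl(prop-2-en-1-yl)stannane
Product: 22 1-[(3S)-3-hydroxy-8-(methoxymethoxy)-2,2-dimethyl-5-(prop-2-en-1-yl)-3,4-dihydro-2H-chromen-6-yl]ethan-1-one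
Conditions: Pd(PPh3)4 (5 mol %), toluene, 100 °C
Reagents that add atoms: none
Why: Stille coupling; the ortho acetyl group helps oxidative addition and an unsubstituted allyl group avoids any α/γ regiochemistry question.

Step 16
Reactants: 22 1-[(3S)-3-hydroxy-8-(methoxymethoxy)-2,2-dimethyl-5-(prop-2-en-1-yl)-3,4-dihydro-2H-chromen-6-yl]ethan-1-one; 23 2-methylbut-2-ene
Product: 24 1-[(3S)-3-hydroxy-8-(methoxymethoxy)-2,2-dimethyl-5-(3-methylbut-2-en-1-yl)-3,4-dihydro-2H-chromen-6-yl]ethan-1-one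
Conditions: second-generation Grubbs catalyst (H2IMes)(PCy3)Cl2Ru=CHPh (5 mol %), 2-methylbut-2-ene (excess), CH2Cl2, 40 °C, sealed
Reagents that add atoms: none
Why: Olefin cross-metathesis turns the terminal allyl group into the prenyl group, driven by loss of propene.

**Union and endgame**

Step 17
Reactants: 24 1-[(3S)-3-hydroxy-8-(methoxymethoxy)-2,2-dimethyl-5-(3-methylbut-2-en-1-yl)-3,4-dihydro-2H-chromen-6-yl]ethan-1-one; 8 4-(methoxymethoxy)-5-(2-methylbut-3-en-2-yl)-2-(prop-2-en-1-yloxy)benzaldehyde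
Product: 25 (2E)-1-[(3S)-3-hydroxy-8-(methoxymethoxy)-2,2-dimethyl-5-(3-methylbut-2-en-1-yl)-3,4-dihydro-2H-chromen-6-yl]-3-[4-(methoxymethoxy)-5-(2-methylbut-3-en-2-yl)-2-(prop-2-en-1-yloxy)phenyl]prop-2-en-1-one
Conditions: KOH, EtOH/H2O, rt
Reagents that add atoms: none
Why: Claisen–Schmidt (crossed aldol) condensation of the only enolisable ketone with a non-enolisable aldehyde; E1cB dehydration gives the E-enone and all protecting groups are base-stable.

Step 18
Reactants: 25 the E-enone of step 17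
Product: 26 1-[(3S)-3-hydroxy-8-(methoxymethoxy)-2,2-dimethyl-5-(3-methylbut-2-en-1-yl)-3,4-dihydro-2H-chromen-6-yl]-3-[4-(methoxymethoxy)-5-(2-methylbut-3-en-2-yl)-2-(prop-2-en-1-yloxy)phenyl]propan-1-one
Conditions: [(Ph3P)CuH]6 (0.4 equiv), H2O (5 equiv), THF, rt
Reagents that add atoms: none
Why: Copper hydride (Stryker) conjugate reduction adds hydride 1,4 to the enone only; the vinyl, prenyl and allyl ether alkenes and the ketone are untouched.

Step 19
Reactants: 26 the saturated ketone of step 18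
Product: 27 3-[2-hydroxy-4-(methoxymethoxy)-5-(2-methylbut-3-en-2-yl)phenyl]-1-[(3S)-3-hydroxy-8-(methoxymethoxy)-2,2-dimethyl-5-(3-methylbut-2-en-1-yl)-3,4-dihydro-2H-chromen-6-yl]propan-1-one
Conditions: Pd(PPh3)4 (5 mol %), morpholine, THF, rt
Reagents that add atoms: none
Why: Tsuji–Trost-type deallylation; zerovalent palladium ionises only the aryl allyl ether and morpholine traps the π-allyl fragment, freeing the ring-A phenol without acid.

Step 20
Reactants: 27 the keto phenol of step 19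
Product: 28 (1S)-3-[2-hydroxy-4-(methoxymethoxy)-5-(2-methylbut-3-en-2-yl)phenyl]-1-[(3S)-3-hydroxy-8-(methoxymethoxy)-2,2-dimethyl-5-(3-methylbut-2-en-1-yl)-3,4-dihydro-2H-chromen-6-yl]propan-1-ol
Conditions: (S)-selective ketoreductase (NADPH-dependent, variant chosen from a screening panel), NADP+ (cat.), i-PrOH (20% v/v), DMSO (10% v/v), KH2PO4/K2HPO4 buffer pH 7.0, 30 °C
Reagents that add atoms: none
Why: Ketoreductase-catalysed asymmetric carbonyl reduction; the enzyme delivers hydride from NADPH to one face of the aryl ketone (catalyst control, independent of the remote 3S centre) to set 1S, with isopropanol recycling the cofactor.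

Step 21
Reactants: 28 the (1S)-diol phenol of step 20
Product: 29 (3S)-8-(methoxymethoxy)-6-[(2R)-7-(methoxymethoxy)-6-(2-methylbut-3-en-2-yl)-3,4-dihydro-2H-chromen-2-yl]-2,2-dimethyl-5-(3-methylbut-2-en-1-yl)-3,4-dihydro-2H-chromen-3-ol
Conditions: PPh3, DIAD, THF (0.02 M), 0 °C to rt
Reagents that add atoms: none
Why: Intramolecular Mitsunobu etherification; the only free phenol displaces the activated benzylic carbinol in a 6-exo SN2 reaction with inversion (1S → 2R), while the neopentyl-type ring carbinol is too hindered to react.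

Step 22
Reactants: 29 the bis-MOM flavan of step 21
Product: 30 (3S)-6-[(2R)-7-hydroxy-6-(2-methylbut-3-en-2-yl)-3,4-dihydro-2H-chromen-2-yl]-2,2-dimethyl-5-(3-methylbut-2-en-1-yl)-3,4-dihydro-2H-chromene-3,8-diol
Conditions: HCl (2 M), MeOH/THF, 40 °C
Reagents that add atoms: none
Why: Acid-catalysed acetal methanolysis removes both aryl MOM groups under conditions too mild to protonate the alkenes or ionise the flavan C2–O bond.

**Compound list**
1 | 2,4-dihydroxybenzaldehyde | O=Cc1ccc(O)cc1O | starting material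
2 | 1-bromo-3-methylbut-2-ene | CC(C)=CCBr | starting material
3 | 2-hydroxy-4-[(3-methylbut-2-en-1-yl)oxy]benzaldehyde | O=Cc1ccc(OCC=C(C)C)cc1O | intermediate
4 | 2-formyl-5-[(3-methylbut-2-en-1-yl)oxy]phenyl 2,2-dimethylpropanoate | O=Cc1ccc(OCC=C(C)C)cc1OC(=O)C(C)(C)C | intermediate
5 | 2-formyl-5-hydroxy-4-(2-methylbut-3-en-2-yl)phenyl 2,2-dimethylpropanoate | O=Cc1cc(C(C)(C)C=C)c(O)cc1OC(=O)C(C)(C)C | intermediate
6 | 2-formyl-5-(methoxymethoxy)-4-(2-methylbut-3-en-2-yl)phenyl 2,2-dimethylpropanoate | O=Cc1cc(C(C)(C)C=C)c(OCOC)cc1OC(=O)C(C)(C)C | intermediate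
7 | 2-hydroxy-4-(methoxymethoxy)-5-(2-methylbut-3-en-2-yl)benzaldehyde | O=Cc1cc(C(C)(C)C=C)c(OCOC)cc1O | intermediate
8 | 4-(methoxymethoxy)-5-(2-methylbut-3-en-2-yl)-2-(prop-2-en-1-yloxy)benzaldehyde | O=Cc1cc(C(C)(C)C=C)c(OCOC)cc1OCC=C | intermediate
9 | 4-bromo-1,2-dimethoxybenzene | COc1ccc(Br)cc1OC | starting material
10 | acetyl chloride | CC(Cl)=O | starting material
11 | 1-(2-bromo-4,5-dimethoxyphenyl)ethan-1-one | CC(=O)c1cc(OC)c(OC)cc1Br | intermediate
12 | 1-(2-bromo-4,5-dihydroxyphenyl)ethan-1-one | CC(=O)c1cc(O)c(O)cc1Br | intermediate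
13 | 3-chloro-3-methylbut-1-yne | C#CC(C)(C)Cl | starting material
14 | 1-{2-bromo-5-hydroxy-4-[(2-methylbut-3-yn-2-yl)oxy]phenyl}ethan-1-one | CC(=O)c1cc(O)c(OC(C)(C)C#C)cc1Br | intermediate
15 | 1-{2-bromo-5-(methoxymethoxy)-4-[(2-methylbut-3-yn-2-yl)oxy]phenyl}ethan-1-one | CC(=O)c1cc(OCOC)c(OC(C)(C)C#C)cc1Br | intermediate
16 | 1-[2-bromo-4-hydroxy-5-(methoxymethoxy)-3-(3-methylbuta-1,2-dien-1-yl)phenyl]ethan-1-one | CC(=O)c1cc(OCOC)c(O)c(C=C=C(C)C)c1Br | intermediate
17 | 1-[5-bromo-8-(methoxymethoxy)-2,2-dimethyl-2H-chromen-6-yl]ethan-1-one | CC(=O)c1cc(OCOC)c2OC(C)(C)C=Cc2c1Br | intermediate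
18 | 1-[(3S,4S)-5-bromo-3,4-epoxy-8-(methoxymethoxy)-2,2-dimethyl-3,4-dihydro-2H-chromen-6-yl]ethan-1-one | CC1(C)Oc2c(OCOC)cc(C(C)=O)c(Br)c2[C@@H]3O[C@H]13 | intermediate
19 | (1RS)-1-[(3S)-5-bromo-3-hydroxy-8-(methoxymethoxy)-2,2-dimethyl-3,4-dihydro-2H-chromen-6-yl]ethan-1-ol | CC(O)c1cc(OCOC)c2OC(C)(C)[C@@H](O)Cc2c1Br | intermediate
20 | 1-[(3S)-5-bromo-3-hydroxy-8-(methoxymethoxy)-2,2-dimethyl-3,4-dihydro-2H-chromen-6-yl]ethan-1-one | CC(=O)c1cc(OCOC)c2OC(C)(C)[C@@H](O)Cc2c1Br | intermediate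
21 | tributyl(prop-2-en-1-yl)stannane | C=CC[Sn](CCCC)(CCCC)CCCC | starting material
22 | 1-[(3S)-3-hydroxy-8-(methoxymethoxy)-2,2-dimethyl-5-(prop-2-en-1-yl)-3,4-dihydro-2H-chromen-6-yl]ethan-1-one | CC(=O)c1cc(OCOC)c2OC(C)(C)[C@@H](O)Cc2c1CC=C | intermediate
23 | 2-methylbut-2-ene | CC=C(C)C | starting material
24 | 1-[(3S)-3-hydroxy-8-(methoxymethoxy)-2,2-dimethyl-5-(3-methylbut-2-en-1-yl)-3,4-dihydro-2H-chromen-6-yl]ethan-1-one | CC(=O)c1cc(OCOC)c2OC(C)(C)[C@@H](O)Cc2c1CC=C(C)C | intermediate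
25 | (2E)-1-[(3S)-3-hydroxy-8-(methoxymethoxy)-2,2-dimethyl-5-(3-methylbut-2-en-1-yl)-3,4-dihydro-2H-chromen-6-yl]-3-[4-(methoxymethoxy)-5-(2-methylbut-3-en-2-yl)-2-(prop-2-en-1-yloxy)phenyl]prop-2-en-1-one | O=C(/C=C/c1cc(C(C)(C)C=C)c(OCOC)cc1OCC=C)c1cc(OCOC)c2OC(C)(C)[C@@H](O)Cc2c1CC=C(C)C | intermediate
26 | 1-[(3S)-3-hydroxy-8-(methoxymethoxy)-2,2-dimethyl-5-(3-methylbut-2-en-1-yl)-3,4-dihydro-2H-chromen-6-yl]-3-[4-(methoxymethoxy)-5-(2-methylbut-3-en-2-yl)-2-(prop-2-en-1-yloxy)phenyl]propan-1-one | O=C(CCc1cc(C(C)(C)C=C)c(OCOC)cc1OCC=C)c1cc(OCOC)c2OC(C)(C)[C@@H](O)Cc2c1CC=C(C)C | intermediate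
27 | 3-[2-hydroxy-4-(methoxymethoxy)-5-(2-methylbut-3-en-2-yl)phenyl]-1-[(3S)-3-hydroxy-8-(methoxymethoxy)-2,2-dimethyl-5-(3-methylbut-2-en-1-yl)-3,4-dihydro-2H-chromen-6-yl]propan-1-one | O=C(CCc1cc(C(C)(C)C=C)c(OCOC)cc1O)c1cc(OCOC)c2OC(C)(C)[C@@H](O)Cc2c1CC=C(C)C | intermediate
28 | (1S)-3-[2-hydroxy-4-(methoxymethoxy)-5-(2-methylbut-3-en-2-yl)phenyl]-1-[(3S)-3-hydroxy-8-(methoxymethoxy)-2,2-dimethyl-5-(3-methylbut-2-en-1-yl)-3,4-dihydro-2H-chromen-6-yl]propan-1-ol | O[C@@H](CCc1cc(C(C)(C)C=C)c(OCOC)cc1O)c1cc(OCOC)c2OC(C)(C)[C@@H](O)Cc2c1CC=C(C)C | intermediate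
29 | (3S)-8-(methoxymethoxy)-6-[(2R)-7-(methoxymethoxy)-6-(2-methylbut-3-en-2-yl)-3,4-dihydro-2H-chromen-2-yl]-2,2-dimethyl-5-(3-methylbut-2-en-1-yl)-3,4-dihydro-2H-chromen-3-ol | C=CC(C)(C)c1cc2c(cc1OCOC)O[C@@H](c1cc(OCOC)c3c(c1CC=C(C)C)C[C@H](O)C(C)(C)O3)CC2 | intermediate
30 | (3S)-6-[(2R)-7-hydroxy-6-(2-methylbut-3-en-2-yl)-3,4-dihydro-2H-chromen-2-yl]-2,2-dimethyl-5-(3-methylbut-2-en-1-yl)-3,4-dihydro-2H-chromene-3,8-diol | C=CC(C)(C)c1cc2c(cc1O)O[C@@H](c1cc(O)c3c(c1CC=C(C)C)C[C@H](O)C(C)(C)O3)CC2 | target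

**Step count**
Total steps: 22. Longest linear sequence: 16 steps (9 → 30, steps 7–22); the ring-A branch (steps 1–6) joins at step 17.

**Three steps most likely to fail**

Step 3 (aromatic Claisen rearrangement of 4). Prenyl aryl ethers can lose the prenyl group or attack C3 at 195 °C. The fallback sets out from 1 and returns at 7, and builds the quaternary benzylic carbon by cross-coupling instead of a sigmatropic shift. Bromination of 1 (Br2, AcOH) gives 5-bromo-2,4-dihydroxybenzaldehyde F1. MOMCl/i-Pr2NEt gives 5-bromo-2,4-bis(methoxymethoxy)benzaldehyde F2. Ethylene glycol/PPTS (toluene, Dean–Stark) gives 2-[5-bromo-2,4-bis(methoxymethoxy)phenyl]-1,3-dioxolane F3. Palladium-catalysed α-arylation of 2-methylpropanal (Pd(OAc)2, rac-BINAP, Cs2CO3, dioxane, 80 °C) fixes the aryl–C(CH3)2 bond at the former C–Br carbon and gives 2-[5-(1,3-dioxolan-2-yl)-2,4-bis(methoxymethoxy)phenyl]-2-methylpropanal F4. Wittig methylenation (Ph3P=CH2, THF) gives 2-[2,4-bis(methoxymethoxy)-5-(2-methylbut-3-en-2-yl)phenyl]-1,3-dioxolane F5. PPTS in wet acetone frees 2,4-bis(methoxymethoxy)-5-(2-methylbut-3-en-2-yl)benzaldehyde F6. Brief dilute HCl in MeOH at rt then removes only the MOM group hydrogen-bonded to the aldehyde and delivers 7.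

Step 20 (ketoreductase reduction of 27). The ortho-prenyl aryl ketone with a long second substituent may be accepted by no panel enzyme, or only with low conversion. The fallback sets out from 27 and returns at 28. It makes the same (1S)-alcohol by Noyori–Ikariya asymmetric transfer hydrogenation (RuCl(p-cymene)[(S,S)-TsDPEN], HCO2H/Et3N 5:2, 40 °C), which reduces aryl alkyl ketones to the S carbinol without touching isolated alkenes; it makes no further compound, F0.

Step 21 (Mitsunobu ring closure of 28). The para-alkoxybenzylic carbinol can ionise (loss of ee) or eliminate to the styrene. The fallback sets out from 27 and returns at 29, and closes ring C at the aryl carbon instead of the carbinol carbon, so the stereocentre is never a reacting centre. PhNTf2/K2CO3 (DMF) converts the phenol of 27 into 2-{3-[(3S)-3-hydroxy-8-(methoxymethoxy)-2,2-dimethyl-5-(3-methylbut-2-en-1-yl)-3,4-dihydro-2H-chromen-6-yl]-3-oxopropyl}-5-(methoxymethoxy)-4-(2-methylbut-3-en-2-yl)phenyl trifluoromethanesulfonate F7. An (R)-selective ketoreductase under the step 20 conditions gives the corresponding (3R)-3-hydroxypropyl aryl triflate F8. Palladium-catalysed intramolecular C–O coupling (Pd(OAc)2, 2-(di-tert-butylphosphino)-1,1′-binaphthyl, K3PO4, toluene, 80 °C) then forms the aryl–O bond with retention at the carbinol carbon and gives 29.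

**Further compounds**
F1 | step 3 | 5-bromo-2,4-dihydroxybenzaldehyde | O=Cc1cc(Br)c(O)cc1O
F2 | step 3 | 5-bromo-2,4-bis(methoxymethoxy)benzaldehyde | O=Cc1cc(Br)c(OCOC)cc1OCOC
F3 | step 3 | 2-[5-bromo-2,4-bis(methoxymethoxy)phenyl]-1,3-dioxolane | Brc1cc(C2OCCO2)c(OCOC)cc1OCOC
F4 | step 3 | 2-[5-(1,3-dioxolan-2-yl)-2,4-bis(methoxymethoxy)phenyl]-2-methylpropanal | O=CC(C)(C)c1cc(C2OCCO2)c(OCOC)cc1OCOC
F5 | step 3 | 2-[2,4-bis(methoxymethoxy)-5-(2-methylbut-3-en-2-yl)phenyl]-1,3-dioxolane | C=CC(C)(C)c1cc(C2OCCO2)c(OCOC)cc1OCOC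
F6 | step 3 | 2,4-bis(methoxymethoxy)-5-(2-methylbut-3-en-2-yl)benzaldehyde | O=Cc1cc(C(C)(C)C=C)c(OCOC)cc1OCOC
F0 | step 20 | none | none
F7 | step 21 | 2-{3-[(3S)-3-hydroxy-8-(methoxymethoxy)-2,2-dimethyl-5-(3-methylbut-2-en-1-yl)-3,4-dihydro-2H-chromen-6-yl]-3-oxopropyl}-5-(methoxymethoxy)-4-(2-methylbut-3-en-2-yl)phenyl trifluoromethanesulfonate | O=C(CCc1cc(C(C)(C)C=C)c(OCOC)cc1OS(=O)(=O)C(F)(F)F)c1cc(OCOC)c2OC(C)(C)[C@@H](O)Cc2c1CC=C(C)C
F8 | step 21 | 2-{(3R)-3-hydroxy-3-[(3S)-3-hydroxy-8-(methoxymethoxy)-2,2-dimethyl-5-(3-methylbut-2-en-1-yl)-3,4-dihydro-2H-chromen-6-yl]propyl}-5-(methoxymethoxy)-4-(2-methylbut-3-en-2-yl)phenyl trifluoromethanesulfonate | O[C@H](CCc1cc(C(C)(C)C=C)c(OCOC)cc1OS(=O)(=O)C(F)(F)F)c1cc(OCOC)c2OC(C)(C)[C@@H](O)Cc2c1CC=C(C)C
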